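A neighbour of these flasks, the spring recipe read early, comes back at the end, and the rule I carry to it is a count: how many turns each catalyst has made by the moment I look.

    partner + free catalyst → catalyst intermediate A (k1 = 1430 M⁻¹ s⁻¹)
    catalyst intermediate C → catalyst intermediate D (k2 = 52.6 s⁻¹)
    partner + precatalyst → free catalyst + spent reagent (k3 = 1.23 M⁻¹ s⁻¹)
    catalyst intermediate A ⇌ catalyst intermediate B (K4 = 1.2, k4 = 183 s⁻¹)
    catalyst intermediate D → free catalyst + product (k5 = 188 s⁻¹)
    substrate + catalyst intermediate B ⇌ catalyst intermediate C (K6 = 2.68 M⁻¹, k6 = 2470 M⁻¹ s⁻¹)
    catalyst intermediate C → spent catalyst (k7 = 0.0281 s⁻¹)
    substrate ⇌ dormant form (K8 = 0.322, k8 = 0.245 s⁻¹)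

in all of them: precatalyst 0.1 mol%
- autumn: substrate 0.073 M (fed, over 25.0 s); partner 2.00 equiv; time 50 s; a stirred flask in which substrate is dosed at a steady rate over 25.0 s without added volume, worked up at 50 s
- noon: substrate 0.073 M; partner 2.00 equiv; time 50 s; a closed flask charged with all of it at once and left for 50 s
- spring: substrate 0.073 M; partner 2.00 equiv (fed, over 25.0 s); time 50 s; a stirred flask in which partner is dosed at a steady rate over 25.0 s without added volume, worked up at 50 s
- winter: substrate 0.073 M; partner 2.00 equiv; a single well-mixed tank run continuously and read at steady state, 50 s in it on average

- the stated concentrations are those of everything mixed, before any reaction; amounts are the same in each set-up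
- the feed brings no volume worth counting
- run time (autumn): 50 s

* the set-up with the highest amount of product at the outlet or at the end, in percent of the substrate put in ("none" if the first two lie within 2 percentage points) (autumn / noon / spring / winter / none)
* amount of product at the outlet or at the end, in percent of the substrate put in, autumn
* amount of product at the outlet or at the end, in percent of the substrate put in, noon
* amount of product at the outlet or at the end, in percent of the substrate put in, spring
* amount of product at the outlet or at the end, in percent of the substrate put in, winter

I reckon noon. Partner turns precatalyst into free catalyst, free catalyst takes up partner to give A, and A exchanges with B. B binds substrate to give C, and C goes on through D to product and free catalyst. Substrate and dormant form relax with a half-life of 0.689 s, far shorter than the run, so the free substrate is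

[substrate] = 0.0552 M, with [partner] = 0.146 M.

C falls back at 922 s⁻¹ and goes forward at 52.6 s⁻¹, faster back than forward, so a binding event counts with the share

5.40%, and B leaves forward at 7.36 s⁻¹.

Per catalyst in B, the round, counting A, B, C, D and free catalyst, holds

0.140 in C, and in total 2.09.

A and B together are the resting state. The turnover clock, product per second per working catalyst at the starting [substrate], is

3.53 s⁻¹.

Activation is pseudo-first-order, with a lag of 5.57 s, so noon counts

157 turns, which at 0.1 mol% is 15.7%.

The weak link is a clock held steady. Substrate falls as product forms, and one catalyst dies per 1870 turns, so I read the clock at mid-run: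

13.8% for noon.

The forecast gives autumn 11.9%, noon 14.1%, spring 11.4%, winter 12.9% and best none, a little above my noon figure. Its ground: “I treated the cycle as quasi-steady”.

The simulation gives autumn 11.9%, noon 14.1%, spring 11.3% and winter 12.9%. Noon stands above winter by 1.2 percentage points, less than the margin of 2 points, so best is none.

That answer turns with the back reaction of C to substrate and B, a part of the matter only, acting together with the reading at 50 s and not at 500 s: without that back reaction noon goes from 14.1% to 62.7%, and read at the later time noon gives 74.5%. In my count that back reaction sits in the share 5.40%. Noon's reading at 0.1 mol% is 141 turns, so over 44.4 s its clock averages 3.17 s⁻¹, below the starting 3.53 s⁻¹.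

For spring read at 30 s, partner is dosed, so the activation exposure reaches the same mark at 16.7 s, and the clock gives 4.69%. The simulation gives 5.14%.

All constants are invented; the result is computed.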